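**Plan**
- Retrosynthesis: (1) the central CH2–CH2 bond between the two allylic carbons is cut (allylic sulfone anion + allylic bromide), which gives two C15 halves that differ only at the isopropenyl-bearing carbon; (2) in each half the cyclopentane bond between the carbinol carbon and the isopropenyl-bearing carbon is cut (carbonyl-ene), which leads both halves back to one common aldehyde; (3) the oxane O–C2 bond is cut (oxa-Michael), which gives an acyclic dihydroxy enal.
- Enabling feature: oxane C2 is the β-carbon of a latent α-branched enal. The cyclopentane carbon attached to it is the enal α-carbon and the carbinol carbon is the former aldehyde carbon. The ring O–CH2 is a hydroxymethyl on the exocyclic olefin, and the carbinol and isopropenyl carbons are the two ends of a 6-methylhept-5-enal ene unit. This copies a plausible biosynthesis from a farnesyl half with two oxidised methyl groups (oxa-Michael, then carbonyl-ene).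
- Forward order: butenolide (temporary ring that fixes the Z olefin and masks both hydroxyls) → olefination → reduction to the dihydroxy enal → oxane (one reaction supplies both halves) → two cyclopentanes by divergent ene closures → union → desulfonylation.
- Stereochemistry: oxane C2 from the chiral amine catalyst; the adjacent carbon from enamine protonation; the carbinol carbon from non-chelated (aluminium) versus chelated (zinc) ene closure, the latter followed by Mitsunobu inversion; the isopropenyl carbon from the cis-fused ene transition state; olefin geometry from the butenolide ring.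

Key step: step 6

Assumption: the pseudoenantiomer of the cinchona amine in step 6 is chosen so that it gives the (R)-configured oxane carbon.

**Step 1**
Reactants: 1 diethyl [2-(methoxy(methyl)amino)-2-oxoethyl]phosphonate; 2 5-bromo-2-methylpent-2-ene
Product: 3 diethyl [1-(methoxy(methyl)amino)-6-methyl-1-oxohept-5-en-2-yl]phosphonate (racemic)
Conditions: NaH, NaI (cat.), THF–DMSO, 0 → 50 °C
Reagents that add atoms: none
Why: The phosphonate-stabilised carbanion of 1 should be alkylated by the primary homoallylic bromide in an SN2 reaction, and the new racemic carbon becomes sp2 in step 4.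

**Step 2**
Reactants: 4 3,3-diethoxyprop-1-ene; 5 4-bromofuran-2(5H)-one
Product: 7 4-(3,3-diethoxypropyl)furan-2(5H)-one, via alkylborane 6 (not isolated)
Conditions: 9-BBN-H, THF, 0 °C → rt; then 5, Pd(dppf)Cl2 (5 mol %), K3PO4, DMF–H2O, 50 °C
Reagents that add atoms: none
Why: Anti-Markovnikov hydroboration of the terminal olefin followed by B-alkyl Suzuki–Miyaura coupling with the β-bromo butenolide (a vinylogous acyl bromide that adds readily to zerovalent palladium) should attach the chain to the lactone ring that later fixes the Z olefin.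

**Step 3**
Reactants: 7 4-(3,3-diethoxypropyl)furan-2(5H)-one
Product: 8 3-(5-oxo-2,5-dihydrofuran-3-yl)propanal
Conditions: 1 M HCl, THF, rt
Reagents that add atoms: water, O
Why: Aqueous acid should hydrolyse the diethyl acetal while the butenolide is inert.

**Step 4**
Reactants: 8 3-(5-oxo-2,5-dihydrofuran-3-yl)propanal; 3 diethyl [1-(methoxy(methyl)amino)-6-methyl-1-oxohept-5-en-2-yl]phosphonate
Product: 9 (2E)-N-methoxy-N-methyl-2-(4-methylpent-3-en-1-yl)-5-(5-oxo-2,5-dihydrofuran-3-yl)pent-2-enamide
Conditions: LiCl, DBU, MeCN, 0 °C → rt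
Reagents that add atoms: none
Why: Horner–Wadsworth–Emmons olefination under mild Masamune–Roush conditions should give the trisubstituted E-enamide (acyl group trans to the chain) without enolising the butenolide.

**Step 5**
Reactants: 9 (2E)-N-methoxy-N-methyl-2-(4-methylpent-3-en-1-yl)-5-(5-oxo-2,5-dihydrofuran-3-yl)pent-2-enamide
Product: 10 (2E,6Z)-8-hydroxy-6-(hydroxymethyl)-2-(4-methylpent-3-en-1-yl)octa-2,6-dienal
Conditions: i-Bu2AlH (5 equiv), THF, −78 → 0 °C; aqueous potassium sodium tartrate
Reagents that add atoms: none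
Why: The aluminium-chelated tetrahedral adduct of the N-methoxy-N-methylamide should survive until work-up and then release the enal, while the butenolide is reduced through its lactol to the ene-1,4-diol whose Z geometry is fixed by the former ring.

**Step 6**
Reactants: 10 (2E,6Z)-8-hydroxy-6-(hydroxymethyl)-2-(4-methylpent-3-en-1-yl)octa-2,6-dienal
Product: 11 (2R)-2-[(2R,5Z)-5-(2-hydroxyethylidene)oxan-2-yl]-6-methylhept-5-enal
Conditions: 9-amino(9-deoxy)epi-quinidine or 9-amino(9-deoxy)epi-quinine (20 mol %; the one of the required handedness), CF3CO2H (40 mol %), toluene, rt; filtration through a short silica pad, used at once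
Reagents that add atoms: none
Why: Proposed new method: the primary amine condenses with the α-branched enal of 10 to an iminium ion, the oxygen of the hydroxymethyl group on C6 adds to the β-carbon C3 to give an enamine, and protonation at C2 followed by hydrolysis releases 11; the closest known reaction types are the secondary-amine-catalysed intramolecular oxa-Michael addition of hydroxy enals and the cinchona primary-amine iminium–enamine activation of α-branched enals towards oxygen, sulfur and carbon nucleophiles. The oxane ring closes in the 6-exo-trig mode and no other ring forms in this step. The oxane carbon C2 is set by the catalyst, whose quinoline unit and ion-paired counter-anion shield one face of the iminium ion. The neighbouring α-carbon is set in the enamine protonation: in the conformer that minimises A(1,3) strain the new ring C2–H bond eclipses the enamine, and the proton from the quinuclidinium N–H should enter anti to the ring C2–C3 bond, which gives the anti (2R,2R) pair. Regioselectivity between the two hydroxyls is secured by geometry, because the C8 hydroxyl could reach C3 only through a seven-membered ring holding a trans double bond. The step needs kinetic control (reversible addition, epimerisable α-carbon), so it is stopped at full conversion and 11 is carried on without storage.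

**Step 7**
Reactants: 11 (2R)-2-[(2R,5Z)-5-(2-hydroxyethylidene)oxan-2-yl]-6-methylhept-5-enal
Product: 12 (1S,2S,5R)-2-[(2R,5Z)-5-(2-hydroxyethylidene)oxan-2-yl]-5-(prop-1-en-2-yl)cyclopentan-1-ol
Conditions: MeAl(OAr)2 (Ar = 4-bromo-2,6-di-tert-butylphenyl; 2.2 equiv), CH2Cl2, −78 °C
Reagents that add atoms: none
Why: Lewis acid promoted intramolecular carbonyl-ene reaction (type 1) of the δ,ε-unsaturated aldehyde, in which the crowded aluminium reagent has one free site and cannot chelate, so the oxanyl group should lie anti to the complexed oxygen (hydroxyl trans to it), and the six-membered ene array is cis-fused to the forming five-membered ring, which places the isopropenyl group cis to the hydroxyl.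

**Step 8**
Reactants: 11 (2R)-2-[(2R,5Z)-5-(2-hydroxyethylidene)oxan-2-yl]-6-methylhept-5-enal
Product: 13 (1R,2S,5S)-2-[(2R,5Z)-5-(2-hydroxyethylidene)oxan-2-yl]-5-(prop-1-en-2-yl)cyclopentan-1-ol
Conditions: ZnBr2 (2 equiv), CH2Cl2, −20 → 0 °C
Reagents that add atoms: none
Why: The same carbonyl-ene closure, but divalent zinc should bridge the aldehyde and oxane oxygens in a six-membered chelate whose small O=C–C–C(oxane) torsion is kept only if hydroxyl and oxanyl group end cis, while the cis-fused ene array again puts the isopropenyl group cis to the hydroxyl (all-cis ring).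

**Step 9**
Reactants: 12 (1S,2S,5R)-2-[(2R,5Z)-5-(2-hydroxyethylidene)oxan-2-yl]-5-(prop-1-en-2-yl)cyclopentan-1-ol
Product: 14 (1S,2S,5R)-2-[(2R,5Z)-5-(2-bromoethylidene)oxan-2-yl]-5-(prop-1-en-2-yl)cyclopentan-1-ol
Conditions: NBS, Me2S, CH2Cl2, −20 → 0 °C
Reagents that add atoms: N-bromosuccinimide, O=C1CCC(=O)N1Br
Why: Corey–Kim halogenation, in which the bromosulfonium salt should activate only the primary allylic hydroxyl for SN2 displacement by bromide and leave the hindered secondary hydroxyl untouched.

**Step 10**
Reactants: 13 (1R,2S,5S)-2-[(2R,5Z)-5-(2-hydroxyethylidene)oxan-2-yl]-5-(prop-1-en-2-yl)cyclopentan-1-ol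
Product: 16 (1R,2S,5S)-2-[(2R,5Z)-5-[2-(benzenesulfonyl)ethylidene]oxan-2-yl]-5-(prop-1-en-2-yl)cyclopentan-1-ol, via allylic bromide 15 (not isolated)
Conditions: NBS, Me2S, CH2Cl2, −20 → 0 °C; then PhSO2Na, n-Bu4NI (cat.), DMF, rt
Reagents that add atoms: sodium benzenesulfinate, [Na+].[O-]S(=O)c1ccccc1
Why: The same chemoselective allylic bromination followed by SN2 S-alkylation of the sulfinate at the primary allylic carbon should give the allylic sulfone with the olefin geometry retained.

**Step 11**
Reactants: 16 (1R,2S,5S)-2-[(2R,5Z)-5-[2-(benzenesulfonyl)ethylidene]oxan-2-yl]-5-(prop-1-en-2-yl)cyclopentan-1-ol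
Product: 18 (1S,2S,5S)-2-[(2R,5Z)-5-[2-(benzenesulfonyl)ethylidene]oxan-2-yl]-5-(prop-1-en-2-yl)cyclopentan-1-ol, via 4-nitrobenzoate 17 (not isolated)
Conditions: PPh3, DIAD, 4-nitrobenzoic acid, toluene, 0 → 40 °C; then K2CO3, MeOH, rt
Reagents that add atoms: 4-nitrobenzoic acid, O=C(O)c1ccc(cc1)[N+](=O)[O-]
Why: In this Mitsunobu reaction the carboxylate should displace the alkoxyphosphonium group with inversion from the ring face that is free of both neighbouring substituents, and methanolysis then frees the hydroxyl, now trans to both neighbours as half 2 requires.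

**Step 12**
Reactants: 18 (1S,2S,5S)-2-[(2R,5Z)-5-[2-(benzenesulfonyl)ethylidene]oxan-2-yl]-5-(prop-1-en-2-yl)cyclopentan-1-ol; 14 (1S,2S,5R)-2-[(2R,5Z)-5-(2-bromoethylidene)oxan-2-yl]-5-(prop-1-en-2-yl)cyclopentan-1-ol
Product: 19 C30 sulfone, 18 alkylated at its sulfonyl-bearing carbon by the allyl unit of 14 (both epimers at that carbon)
Conditions: 18, n-BuLi (2.05 equiv), THF–DMPU, −78 °C; then 14 as its lithium alkoxide (LiN(SiMe3)2, 1.0 equiv, THF, −78 °C), −78 → −30 °C; aqueous NH4Cl
Reagents that add atoms: none
Why: The sulfonyl-stabilised allylic carbanion should be alkylated at its α-carbon by the primary allylic bromide (SN2), which forms the central bond with both trisubstituted olefins intact, and the new sulfonyl-bearing stereocentre is removed in step 13.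

**Step 13**
Reactants: 19 C30 sulfone
Product: 20 target, (1S,2S,5R)-2-[(2R,5Z)-5-{4-[(3Z,6R)-6-[(1S,2S,3S)-2-hydroxy-3-(prop-1-en-2-yl)cyclopentyl]oxan-3-ylidene]butylidene}oxan-2-yl]-5-(prop-1-en-2-yl)cyclopentan-1-ol
Conditions: Pd(dppp)Cl2 (10 mol %), LiBHEt3 (6 equiv), THF, 0 °C → rt
Reagents that add atoms: none
Why: Palladium-catalysed reductive desulfonylation, in which ionisation to the π-allyl complex and hydride delivery to the former sulfonyl carbon should give the 1,5-diene with position and geometry of the olefin retained.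

**Compound list**
1 | diethyl [2-(methoxy(methyl)amino)-2-oxoethyl]phosphonate | CCOP(=O)(CC(=O)N(C)OC)OCC | starting material
2 | 5-bromo-2-methylpent-2-ene | CC(C)=CCCBr | starting material
3 | diethyl [1-(methoxy(methyl)amino)-6-methyl-1-oxohept-5-en-2-yl]phosphonate (racemic) | CCOP(=O)(OCC)C(CCC=C(C)C)C(=O)N(C)OC | intermediate
4 | 3,3-diethoxyprop-1-ene | C=CC(OCC)OCC | starting material
5 | 4-bromofuran-2(5H)-one | O=C1C=C(Br)CO1 | starting material
6 | 9-(3,3-diethoxypropyl)-9-borabicyclo[3.3.1]nonane | CCOC(CCB1C2CCCC1CCC2)OCC | intermediate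
7 | 4-(3,3-diethoxypropyl)furan-2(5H)-one | CCOC(CCC1=CC(=O)OC1)OCC | intermediate
8 | 3-(5-oxo-2,5-dihydrofuran-3-yl)propanal | O=CCCC1=CC(=O)OC1 | intermediate
9 | (2E)-N-methoxy-N-methyl-2-(4-methylpent-3-en-1-yl)-5-(5-oxo-2,5-dihydrofuran-3-yl)pent-2-enamide | CON(C)C(=O)/C(CCC=C(C)C)=C/CCC1=CC(=O)OC1 | intermediate
10 | (2E,6Z)-8-hydroxy-6-(hydroxymethyl)-2-(4-methylpent-3-en-1-yl)octa-2,6-dienal | O=C/C(CCC=C(C)C)=C/CC/C(CO)=C/CO | intermediate
11 | (2R)-2-[(2R,5Z)-5-(2-hydroxyethylidene)oxan-2-yl]-6-methylhept-5-enal | CC(C)=CCC[C@H]([C@H]1CC/C(=C/CO)CO1)C=O | intermediate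
12 | (1S,2S,5R)-2-[(2R,5Z)-5-(2-hydroxyethylidene)oxan-2-yl]-5-(prop-1-en-2-yl)cyclopentan-1-ol (hydroxyl trans to oxanyl, cis to isopropenyl) | C=C(C)[C@H]1CC[C@H]([C@H]2CC/C(=C/CO)CO2)[C@H]1O | intermediate
13 | (1R,2S,5S)-2-[(2R,5Z)-5-(2-hydroxyethylidene)oxan-2-yl]-5-(prop-1-en-2-yl)cyclopentan-1-ol (all-cis) | C=C(C)[C@@H]1CC[C@H]([C@H]2CC/C(=C/CO)CO2)[C@@H]1O | intermediate
14 | (1S,2S,5R)-2-[(2R,5Z)-5-(2-bromoethylidene)oxan-2-yl]-5-(prop-1-en-2-yl)cyclopentan-1-ol | C=C(C)[C@H]1CC[C@H]([C@H]2CC/C(=C/CBr)CO2)[C@H]1O | intermediate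
15 | (1R,2S,5S)-2-[(2R,5Z)-5-(2-bromoethylidene)oxan-2-yl]-5-(prop-1-en-2-yl)cyclopentan-1-ol | C=C(C)[C@@H]1CC[C@H]([C@H]2CC/C(=C/CBr)CO2)[C@@H]1O | intermediate
16 | (1R,2S,5S)-2-[(2R,5Z)-5-[2-(benzenesulfonyl)ethylidene]oxan-2-yl]-5-(prop-1-en-2-yl)cyclopentan-1-ol | C=C(C)[C@@H]1CC[C@H]([C@H]2CC/C(=C/CS(=O)(=O)c3ccccc3)CO2)[C@@H]1O | intermediate
17 | (1S,2R,5S)-2-[(2R,5Z)-5-[2-(benzenesulfonyl)ethylidene]oxan-2-yl]-5-(prop-1-en-2-yl)cyclopentyl 4-nitrobenzoate (the descriptor at C2 changes by priority only) | C=C(C)[C@@H]1CC[C@H]([C@H]2CC/C(=C/CS(=O)(=O)c3ccccc3)CO2)[C@H]1OC(=O)c4ccc(cc4)[N+](=O)[O-] | intermediate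
18 | (1S,2S,5S)-2-[(2R,5Z)-5-[2-(benzenesulfonyl)ethylidene]oxan-2-yl]-5-(prop-1-en-2-yl)cyclopentan-1-ol | C=C(C)[C@@H]1CC[C@H]([C@H]2CC/C(=C/CS(=O)(=O)c3ccccc3)CO2)[C@H]1O | intermediate
19 | C30 sulfone: the target skeleton with a benzenesulfonyl group on the central carbon next to the olefin of half 2 (both epimers) | C=C(C)[C@H]1CC[C@H]([C@H]2CC/C(=C/CC(/C=C3/CC[C@H]([C@H]4CC[C@@H](C(=C)C)[C@@H]4O)OC3)S(=O)(=O)c5ccccc5)CO2)[C@H]1O | intermediate
20 | (1S,2S,5R)-2-[(2R,5Z)-5-{4-[(3Z,6R)-6-[(1S,2S,3S)-2-hydroxy-3-(prop-1-en-2-yl)cyclopentyl]oxan-3-ylidene]butylidene}oxan-2-yl]-5-(prop-1-en-2-yl)cyclopentan-1-ol | C=C(C)[C@H]1CC[C@H]([C@H]2CC/C(=C/CC/C=C3/CC[C@H]([C@H]4CC[C@@H](C(=C)C)[C@@H]4O)OC3)CO2)[C@H]1O | target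

**Step count and risks**
Total steps: 13. Longest linear sequence: 10 steps (steps 2, 3, 4, 5, 6, 8, 10, 11, 12, 13).

Steps most likely to fail:

1. Step 6. The conjugate addition of an aliphatic hydroxyl to a hindered α-branched iminium ion may be slow or reversible, facial control at the β-carbon may be low, the enamine protonation may be unselective, and retro-addition or α-epimerisation may erode the product on standing. The fallback uses known chemistry and sets out from 8. Horner–Wadsworth–Emmons reaction of 8 with 1 (LiCl, DBU) gives the unbranched enamide F1. Reduction with i-Bu2AlH gives the dihydroxy enal F2. Intramolecular oxa-Michael addition catalysed by α,α-diphenylprolinol trimethylsilyl ether and benzoic acid (enantiomer chosen for the 2R ring carbon) gives the oxanyl acetaldehyde F3. Condensation with (S)-1-amino-2-(methoxymethyl)pyrrolidine gives the hydrazone F4. Deprotonation (LDA, 2.2 equiv) and auxiliary-controlled alkylation with 5-iodo-2-methylpent-2-ene give the alkylated hydrazone F5. Two-phase cleavage with aqueous oxalic acid returns to the route at 11.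

2. Step 8. Chelation by zinc may be incomplete, or the closure may turn stepwise and cationic with halide capture, so that the carbinol configuration is not controlled. The fallback sets out from 11 and avoids both the chelate and the later inversion. A confined chiral imidodiphosphoric acid catalyses a carbonyl-ene cyclisation that is known to give trans hydroxyl/alkenyl five-membered rings, with the catalyst enantiomer chosen so that the hydroxyl is also trans to the oxanyl group; this gives the trans,trans diol F6. Corey–Kim bromination gives the allylic bromide F7, and sodium benzenesulfinate returns to the route at 18. If both Lewis acid closures of steps 7 and 8 turn out trans rather than cis with respect to hydroxyl and isopropenyl, the two series exchange roles: the non-chelated series then leads to half 2 and the chelated, inverted series to half 1.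

3. Step 11. Activation of the doubly flanked hydroxyl as the alkoxyphosphonium ion may be slow, so that elimination to the cyclopentene or acylation with retention competes with substitution. The fallback sets out from 16 and replaces the redox condensation by a sulfonate displacement (Lattrell–Dax inversion). Tf2O and pyridine give the triflate F8. Potassium nitrite in DMF displaces it from the open face to give the nitrite ester F9, which hydrolyses on aqueous work-up and returns to the route at 18.

**Further compounds**
F1 | step 6 | (2E)-N-methoxy-N-methyl-5-(5-oxo-2,5-dihydrofuran-3-yl)pent-2-enamide | CON(C)C(=O)/C=C/CCC1=CC(=O)OC1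
F2 | step 6 | (2E,6Z)-8-hydroxy-6-(hydroxymethyl)octa-2,6-dienal | O=C/C=C/CC/C(CO)=C/CO
F3 | step 6 | 2-[(2R,5Z)-5-(2-hydroxyethylidene)oxan-2-yl]acetaldehyde | O=CC[C@H]1CC/C(=C/CO)CO1
F4 | step 6 | (E)-hydrazone of F3 with (S)-1-amino-2-(methoxymethyl)pyrrolidine | COC[C@@H]1CCCN1/N=C/C[C@H]2CC/C(=C/CO)CO2
F5 | step 6 | (E)-hydrazone of 11 with (S)-1-amino-2-(methoxymethyl)pyrrolidine | COC[C@@H]1CCCN1/N=C/[C@H](CCC=C(C)C)[C@H]2CC/C(=C/CO)CO2
F6 | step 8 | (1S,2S,5S)-2-[(2R,5Z)-5-(2-hydroxyethylidene)oxan-2-yl]-5-(prop-1-en-2-yl)cyclopentan-1-ol | C=C(C)[C@@H]1CC[C@H]([C@H]2CC/C(=C/CO)CO2)[C@H]1O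
F7 | step 8 | (1S,2S,5S)-2-[(2R,5Z)-5-(2-bromoethylidene)oxan-2-yl]-5-(prop-1-en-2-yl)cyclopentan-1-ol | C=C(C)[C@@H]1CC[C@H]([C@H]2CC/C(=C/CBr)CO2)[C@H]1O
F8 | step 11 | (1R,2R,5S)-2-[(2R,5Z)-5-[2-(benzenesulfonyl)ethylidene]oxan-2-yl]-5-(prop-1-en-2-yl)cyclopentyl trifluoromethanesulfonate | C=C(C)[C@@H]1CC[C@H]([C@H]2CC/C(=C/CS(=O)(=O)c3ccccc3)CO2)[C@@H]1OS(=O)(=O)C(F)(F)F
F9 | step 11 | (1S,2R,5S)-2-[(2R,5Z)-5-[2-(benzenesulfonyl)ethylidene]oxan-2-yl]-5-(prop-1-en-2-yl)cyclopentyl nitrite | C=C(C)[C@@H]1CC[C@H]([C@H]2CC/C(=C/CS(=O)(=O)c3ccccc3)CO2)[C@H]1ON=O
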